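**Strategy.** Everything rests on cutting the bond between C8 of one 7-methoxycoumarin ring and the benzylic carbon C1′ of the (1′R,2′R) side chain. This carbon bears the bridging ether oxygen, so it is a latent acetal carbon. The precursor is a 1,3-dioxolane (both C2 epimers) that ties it to the erythro diol of the other half, whose isopropenyl group is held as acetyl to exclude Prins closure. Silyl triflate opens the acetal; the C2′ benzoate captures the oxocarbenium ion, and a coumarin-8-ylzinc reagent opens the resulting dioxolanylium ion with inversion. One operation thus joins the halves, sets C1′ and frees the C2′ hydroxyl of the other half.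

Key step: step 10

Remark: side-chain atoms are numbered C1′ (benzylic), C2′ (carbinol) and C3′. The target is read from its SMILES as a (1′R,2′R) (threo) unit etherified at C1′ with a (1′S,2′R) (erythro) unit.

Step 1
Reactants: 1 umbelliferone (7-hydroxy-2H-chromen-2-one)
Product: 2 7-hydroxy-2-oxo-2H-chromene-8-carbaldehyde
Conditions: hexamethylenetetramine, AcOH, 95 °C; then aq. HCl, 70 °C
Reagents that add atoms: hexamethylenetetramine (C1N2CN3CN1CN(C2)C3); water (O)
Why: Duff formylation; the phenol directs the iminium electrophile ortho, and C8, between the hydroxyl and the ring oxygen, is the most nucleophilic position of a 7-hydroxycoumarin.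

Step 2
Reactants: 2 7-hydroxy-2-oxo-2H-chromene-8-carbaldehyde
Product: 3 7-methoxy-2-oxo-2H-chromene-8-carbaldehyde
Conditions: MeI, K2CO3, acetone, reflux
Reagents that add atoms: iodomethane (CI)
Why: Williamson ether synthesis; the phenoxide is the only nucleophile present.

Step 3
Reactants: 3 7-methoxy-2-oxo-2H-chromene-8-carbaldehyde; 4 hydroxyacetone (excess)
Product: 5 8-[(1S,2S)-1,2-dihydroxy-3-oxobutyl]-7-methoxy-2H-chromen-2-one
Conditions: L-proline (30 mol %), DMSO, rt
Reagents that add atoms: none
Why: Proline-catalysed direct aldol reaction; the (E)-enamine formed at the hydroxylated carbon of hydroxyacetone should add to the aldehyde through the carboxylic-acid-bound chair-like transition state, which sets both stereocentres of the erythro half as the anti (1S,2S) diol under catalyst control.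

Step 4
Reactants: 6 2,2-dimethoxyacetaldehyde (dried solution in THF); 7 isopropenylmagnesium bromide
Product: 8 rac-1,1-dimethoxy-3-methylbut-3-en-2-ol
Conditions: THF, −78 → 0 °C; then aq. NH4Cl
Reagents that add atoms: none
Why: Grignard addition to the aldehyde; the acetal is inert to the reagent.

Step 5
Reactants: 8 rac-1,1-dimethoxy-3-methylbut-3-en-2-ol
Product: 9 (R)-1,1-dimethoxy-3-methylbut-3-en-2-ol
Conditions: Ti(OiPr)4 (cat.), D-(−)-diisopropyl tartrate, t-BuOOH (0.6 equiv), 4 Å MS, CH2Cl2, −20 °C
Reagents that add atoms: none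
Why: Sharpless kinetic resolution; with the D-(−)-tartrate the (S)-alcohol, whose acetal substituent points away from the oxygen-delivering face, should be epoxidised fast, so the (R)-alcohol that carries the future C2′ of the threo half is recovered.

Step 6
Reactants: 9 (R)-1,1-dimethoxy-3-methylbut-3-en-2-ol
Product: 10 (R)-1,1-dimethoxy-3-methylbut-3-en-2-yl benzoate
Conditions: BzCl, pyridine, DMAP (cat.), CH2Cl2, 0 °C → rt
Reagents that add atoms: benzoyl chloride (O=C(Cl)c1ccccc1)
Why: DMAP-catalysed acylation of the secondary alcohol; it installs the group that later participates at C1′, and the stereocentre is untouched.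

Step 7
Reactants: 5 8-[(1S,2S)-1,2-dihydroxy-3-oxobutyl]-7-methoxy-2H-chromen-2-one; 10 (R)-1,1-dimethoxy-3-methylbut-3-en-2-yl benzoate
Product: 11 (1R)-1-[(4S,5S)-4-acetyl-5-(7-methoxy-2-oxo-2H-chromen-8-yl)-1,3-dioxolan-2-yl]-2-methylprop-2-en-1-yl benzoate (both C2 epimers)
Conditions: CSA (cat.), PhMe, 4 Å MS, 45 °C
Reagents that add atoms: none
Why: Acid-catalysed transacetalisation; the 1,2-diol should close the five-membered acetal with loss of methanol, and the configuration at the acetal carbon is neither controlled nor needed.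

Step 8
Reactants: 1 umbelliferone
Product: 12 7-hydroxy-8-iodo-2H-chromen-2-one
Conditions: I2, KI, aq. NH3, rt
Reagents that add atoms: iodine (II)
Why: Electrophilic aromatic iodination of the phenoxide, which should go to C8 for the same reason as in step 1.

Step 9
Reactants: 12 7-hydroxy-8-iodo-2H-chromen-2-one
Product: 13 8-iodo-7-methoxy-2H-chromen-2-one
Conditions: MeI, K2CO3, acetone, reflux
Reagents that add atoms: iodomethane (CI)
Why: Williamson ether synthesis on the phenoxide.

Step 10
Reactants: 13 8-iodo-7-methoxy-2H-chromen-2-one; 11 dioxolane (both C2 epimers)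
Product: 16 (1R,2R)-1-{[(1S,2S)-2-hydroxy-1-(7-methoxy-2-oxo-2H-chromen-8-yl)-3-oxobutyl]oxy}-1-(7-methoxy-2-oxo-2H-chromen-8-yl)-3-methylbut-3-en-2-yl benzoate, via arylzinc iodide 14 (not isolated), via trimethylsilyl ether 15 (not isolated)
Conditions: Zn dust, LiCl, THF, 40 °C; solvent exchange to PhMe/CH2Cl2; 11, TMSOTf, −78 → −20 °C; then aq. citric acid
Reagents that add atoms: none
Why: TMSOTf should silylate the less hindered dioxolane oxygen next to the acetyl group and break that C–O bond, which places the oxocarbenium ion on the benzylic oxygen, remote from the electron-withdrawing ketone; the C2′ benzoate carbonyl then closes onto the cationic carbon (5-exo-trig) to give the 4,5-trans 1,3-dioxolan-2-ylium ion, which both acetal epimers of 11 reach. The arylzinc reagent 14 opens this ion at C1′ by SN2-type attack anti to the acyloxy oxygen, which forms the C8–C1′ bond and gives the (1′R) configuration, threo to the (R)-C2′ benzoate. The closest known reaction types are the Lewis-acid-mediated opening of cyclic acetals by organometallic reagents and the 1,2-trans C-arylation of 2-O-acyl glycosyl donors with arylzinc reagents. The new stereocentre is thus controlled by the C2′ stereocentre through the participating benzoate and not by the acetal carbon, which makes the step stereoconvergent. The step needs cleavage of the acetal C–O bond on the acetyl side (secured by the inductive effect of the ketone and by the hindered benzylic oxygen) and attack of the arylzinc on the cation in preference to ketone, benzoate and lactones (organozinc halides do not add to these at low temperature). No alkene stands homoallylic to the cationic oxygen, so Prins cyclisation cannot compete.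

Step 11
Reactants: 16 ketone from step 10
Product: 17 (1R,2R)-1-{[(1S,2R)-2-hydroxy-1-(7-methoxy-2-oxo-2H-chromen-8-yl)-3-methylbut-3-en-1-yl]oxy}-1-(7-methoxy-2-oxo-2H-chromen-8-yl)-3-methylbut-3-en-2-yl benzoate
Conditions: Zn, CH2Br2, TiCl4, THF/CH2Cl2, 0 °C → rt
Reagents that add atoms: dibromomethane (BrCBr)
Why: Lombardo methylenation; the non-basic titanium methylidene reagent should convert the methyl ketone into the isopropenyl group without epimerising C2′ and should leave benzoate, lactones and the free hydroxyl alone.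

Step 12
Reactants: 17 benzoate from step 11
Product: 18 8-[(1R,2R)-2-hydroxy-1-{[(1S,2R)-2-hydroxy-1-(7-methoxy-2-oxo-2H-chromen-8-yl)-3-methylbut-3-en-1-yl]oxy}-3-methylbut-3-en-1-yl]-7-methoxy-2H-chromen-2-one
Conditions: K2CO3, MeOH, rt
Reagents that add atoms: none
Why: Base-catalysed transesterification (methanolysis) of the benzoate; no stereocentre of the product is base-labile, and the coumarin lactones should survive these mild conditions.

**Compound list**

1 | umbelliferone (7-hydroxy-2H-chromen-2-one) | O=c1ccc2ccc(O)cc2o1 | starting material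
2 | 7-hydroxy-2-oxo-2H-chromene-8-carbaldehyde | O=Cc1c(O)ccc2ccc(=O)oc12 | intermediate
3 | 7-methoxy-2-oxo-2H-chromene-8-carbaldehyde | COc1ccc2ccc(=O)oc2c1C=O | intermediate
4 | hydroxyacetone | CC(=O)CO | starting material
5 | 8-[(1S,2S)-1,2-dihydroxy-3-oxobutyl]-7-methoxy-2H-chromen-2-one | O[C@@H](c1c(OC)ccc2ccc(=O)oc12)[C@H](O)C(C)=O | intermediate
6 | 2,2-dimethoxyacetaldehyde | COC(OC)C=O | starting material
7 | isopropenylmagnesium bromide | CC(=C)[Mg]Br | starting material
8 | rac-1,1-dimethoxy-3-methylbut-3-en-2-ol | C=C(C)C(O)C(OC)OC | intermediate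
9 | (R)-1,1-dimethoxy-3-methylbut-3-en-2-ol | C=C(C)[C@@H](O)C(OC)OC | intermediate
10 | (R)-1,1-dimethoxy-3-methylbut-3-en-2-yl benzoate | C=C(C)[C@@H](OC(=O)c1ccccc1)C(OC)OC | intermediate
11 | (1R)-1-[(4S,5S)-4-acetyl-5-(7-methoxy-2-oxo-2H-chromen-8-yl)-1,3-dioxolan-2-yl]-2-methylprop-2-en-1-yl benzoate, both C2 epimers | O1[C@@H](c2c(OC)ccc3ccc(=O)oc23)[C@H](OC1[C@H](OC(=O)c4ccccc4)C(C)=C)C(C)=O | intermediate
12 | 7-hydroxy-8-iodo-2H-chromen-2-one | Oc1ccc2ccc(=O)oc2c1I | intermediate
13 | 8-iodo-7-methoxy-2H-chromen-2-one | COc1ccc2ccc(=O)oc2c1I | intermediate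
14 | (7-methoxy-2-oxo-2H-chromen-8-yl)zinc iodide (LiCl complex) | COc1ccc2ccc(=O)oc2c1[Zn]I | intermediate
15 | trimethylsilyl ether of 16 at the C2′ hydroxyl of the ketone half | C=C(C)[C@@H](OC(=O)c1ccccc1)[C@H](O[C@@H](c1c(OC)ccc2ccc(=O)oc12)[C@H](O[Si](C)(C)C)C(C)=O)c1c(OC)ccc2ccc(=O)oc12 | intermediate
16 | (1R,2R)-1-{[(1S,2S)-2-hydroxy-1-(7-methoxy-2-oxo-2H-chromen-8-yl)-3-oxobutyl]oxy}-1-(7-methoxy-2-oxo-2H-chromen-8-yl)-3-methylbut-3-en-2-yl benzoate | C=C(C)[C@@H](OC(=O)c1ccccc1)[C@H](O[C@@H](c1c(OC)ccc2ccc(=O)oc12)[C@H](O)C(C)=O)c1c(OC)ccc2ccc(=O)oc12 | intermediate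
17 | (1R,2R)-1-{[(1S,2R)-2-hydroxy-1-(7-methoxy-2-oxo-2H-chromen-8-yl)-3-methylbut-3-en-1-yl]oxy}-1-(7-methoxy-2-oxo-2H-chromen-8-yl)-3-methylbut-3-en-2-yl benzoate | C=C(C)[C@@H](OC(=O)c1ccccc1)[C@H](O[C@@H](c1c(OC)ccc2ccc(=O)oc12)[C@H](O)C(=C)C)c1c(OC)ccc2ccc(=O)oc12 | intermediate
18 | 8-[(1R,2R)-2-hydroxy-1-{[(1S,2R)-2-hydroxy-1-(7-methoxy-2-oxo-2H-chromen-8-yl)-3-methylbut-3-en-1-yl]oxy}-3-methylbut-3-en-1-yl]-7-methoxy-2H-chromen-2-one | C=C(C)[C@@H](O)[C@H](O[C@@H](c1c(OC)ccc2ccc(=O)oc12)[C@H](O)C(=C)C)c1c(OC)ccc2ccc(=O)oc12 | target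

**Step count and risks**

Total steps: 12. Longest linear sequence: 7 steps (1 → 2 → 3 → 7 → 10 → 11 → 12).

Steps most likely to fail:

Step 10 (key step). The acetal may open at the other C–O bond, or the hindered arylzinc reagent may attack too slowly, so that the cation decays by elimination, by attack at the benzoxonium carbon or by facial leakage through the open oxocarbenium ion. The fallback sets out from 13 (with 11) and comes back at 16, and brings the aryl group in on boron instead of zinc. Miyaura borylation of 13 (B2pin2, Pd(dppf)Cl2, KOAc, dioxane, 80 °C) would give 7-methoxy-8-(4,4,5,5-tetramethyl-1,3,2-dioxaborolan-2-yl)-2H-chromen-2-one F1. KHF2 in aqueous methanol would convert it into potassium (7-methoxy-2-oxo-2H-chromen-8-yl)trifluoroborate F2. F2, 11 and BF3·OEt2 in CH2Cl2/MeCN at 0 °C (the known ether synthesis from acetals and organotrifluoroborates) would then give 16 after aqueous work-up. In that reaction the aryldifluoroborane acts as the Lewis acid, can chelate between the acetyl oxygen and the acetal oxygen that must leave, and delivers the aryl group within the ion pair.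

Step 3. Facial and anti/syn discrimination may be poor with a di-ortho-substituted aromatic aldehyde, and retro-aldol equilibration may erode the diol. The fallback sets out from 3 and comes back at 5. Wittig reaction of 3 with 1-(triphenylphosphoranylidene)propan-2-one would give (E)-7-methoxy-8-(3-oxobut-1-en-1-yl)-2H-chromen-2-one F3. Lanthanum–BINOL-catalysed nucleophilic epoxidation with t-BuOOH, using the ligand enantiomer that gives the (2R,3S)-oxirane, would give 8-[(2R,3S)-3-acetyloxiran-2-yl]-7-methoxy-2H-chromen-2-one F4. Acid-catalysed hydrolysis (dilute HClO4, THF/H2O, 0 °C) should open F4 at the benzylic carbon with inversion and give the anti diol 5.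

Step 11. The titanium reagent is Lewis acidic and may trigger β-elimination or epimerisation next to the ketone, or ionise the bis-benzylic ether. The fallback sets out from 16 and comes back at 17 by a Peterson olefination. Addition of (trimethylsilyl)methylmagnesium chloride/CeCl3 in THF at −78 °C to the ketone of 16 should give the β-hydroxysilane (1R,2R)-1-{[(1S,2S)-2,3-dihydroxy-1-(7-methoxy-2-oxo-2H-chromen-8-yl)-3-methyl-4-(trimethylsilyl)butyl]oxy}-1-(7-methoxy-2-oxo-2H-chromen-8-yl)-3-methylbut-3-en-2-yl benzoate F5. Acid-promoted elimination (CSA cat., CH2Cl2, 0 °C) of F5 would then give 17.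

Further compounds
F1 | step 10 | 7-methoxy-8-(4,4,5,5-tetramethyl-1,3,2-dioxaborolan-2-yl)-2H-chromen-2-one | COc1ccc2ccc(=O)oc2c1B1OC(C)(C)C(C)(C)O1
F2 | step 10 | potassium (7-methoxy-2-oxo-2H-chromen-8-yl)trifluoroborate | [K+].COc1ccc2ccc(=O)oc2c1[B-](F)(F)F
F3 | step 3 | (E)-7-methoxy-8-(3-oxobut-1-en-1-yl)-2H-chromen-2-one | CC(=O)/C=C/c1c(OC)ccc2ccc(=O)oc12
F4 | step 3 | 8-[(2R,3S)-3-acetyloxiran-2-yl]-7-methoxy-2H-chromen-2-one | O1[C@H](c2c(OC)ccc3ccc(=O)oc23)[C@H]1C(C)=O
F5 | step 11 | (1R,2R)-1-{[(1S,2S)-2,3-dihydroxy-1-(7-methoxy-2-oxo-2H-chromen-8-yl)-3-methyl-4-(trimethylsilyl)butyl]oxy}-1-(7-methoxy-2-oxo-2H-chromen-8-yl)-3-methylbut-3-en-2-yl benzoate (C3 epimers) | C=C(C)[C@@H](OC(=O)c1ccccc1)[C@H](O[C@@H](c1c(OC)ccc2ccc(=O)oc12)[C@H](O)C(C)(O)C[Si](C)(C)C)c1c(OC)ccc2ccc(=O)oc12
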